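I began from an invariant: when two first-order steps leave the same species, the ratio of their rates equals the ratio of their constants, whatever the concentration of that species does.

    Z → E (k1 = 0.0375 /s)
    L ⇌ Z (K2 = 1.43, k2 = 0.0309 /s)
    2 L → L2 (k3 = 0.319 /M/s)
    Z → Q (k4 = 0.0158 /s)

| flask | L | remark | time |
|---|---|---|---|
| south-west | 13 mM | a single well-mixed tank run continuously and read at steady state, 4.0 min in it on average |  |
| south-east | 13 mM | everything together in a closed stirred flask, run for 4.0 min | 4.0 min |

1. the set-up with the highest share of Q in all that became Q or E, at the outlet or at the end ("none" if the first two lie within 2 percentage points) (south-west / south-east / none)
2. share of Q in all that became Q or E, at the outlet or at the end, south-west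
3. share of Q in all that became Q or E, at the outlet or at the end, south-east

- percentages count the L that a species holds: one L2 counts as two
- for a step with 2 of a species take k times the square, and two of it per event
- the stated concentrations are those of everything mixed, before any reaction; amounts are the same in each set-up
- run time (south-east): 4.0 min

I first compared the two rates at one moment. Q forms at 0.0158 /s times cZ and E at 0.0375 /s times cZ, so cZ cancels, and E forms 2.37 times as fast as Q.

Next I asked whether this comparison drifts. The ratio contains neither time nor cZ, and in the scheme neither Q nor E returns to Z. I therefore named the branching share, the part of Z's forward exit that goes to Q, which the field calls selectivity, and reckoned it as 29.6%.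

Last I asked whether the vessel matters. In the south-west tank, Q and E are made in this ratio at steady state and washed out alike. In the south-east flask, both build up from one cZ history, so the ratio of their totals is the same. I therefore expected the same share in both set-ups, a gap inside the margin of 2 percentage points.

The forecast gave 29.6% for south-west, 29.6% for south-east and the verdict none, holding that “This share does not depend on the Z concentration history”.

The simulation gave 29.6% for the south-west tank and 29.6% for the south-east flask, so the verdict was none. Q was less at the south-west outlet, 22.2%, than at the south-east end, 25.2%. Dividing the south-west amount by 29.6% puts Q plus E there at 75.0% of the L charged. In a neighbour like south-east but charged with 3.2 mM of L, E came to 66.6% at 4.00 min; E is the part of Q plus E that 29.6% leaves over, so that amount of E goes with 28.0% of Q, and the Q that stood there was 28.1%.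

All constants are invented; the rest is arithmetic.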